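## Retrosynthetic overview

1. Feature: ring A (C4a, C5, C6, C7, C8, C8a) bears oxygen on C5, C7 and C8a (O1). Without the O7-methyl and the C6-prenyl group it is phloroglucinol, in which any C–H can serve as C4a and either neighbouring O–H as O1.
2. The two ring-B pivalates come off last. The C6–CH2 bond is traced by a [3,3] shift to an O5 1,1-dimethylallyl ether (made from the O5 dimethylpropargyl ether), and the O7-methyl to a 5,7-diol.
3. Key disconnection: C4–C4a and O1–C2 of the pyranone, leading to phloroglucinol and a 2-aryl-3-(dimethylamino)acrylate that delivers C2, C3, C4 and ring B.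
4. The enaminoester is made from 2,4-dihydroxyphenylacetic acid by esterification, double pivaloylation and aminomethylenation with DMF dimethyl acetal.
5. Ring order: both benzene rings are bought, and the pyranone is the only ring built (step 4).

Key step: step 4

Assumption: the target has no stereocentre, its prenyl alkene carries two identical methyl groups, and rotation about C3–C1' is free. The compound is therefore achiral and no enantiocontrol is needed.

## Route

Step 1
Reactants: 1 2,4-dihydroxyphenylacetic acid
Product: 2 methyl 2,4-dihydroxyphenylacetate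
Conditions: MeOH, H2SO4 (cat.), reflux
Reagents that add atoms: methanol, SMILES CO
Why: Fischer esterification: in a large excess of methanol the open-chain methyl ester should be favoured over the benzofuran-2(3H)-one that the 2-hydroxy acid can form, while the phenols stay untouched.

Step 2
Reactants: 2 methyl 2,4-dihydroxyphenylacetate
Product: 3 methyl 2,4-bis(pivaloyloxy)phenylacetate
Conditions: PivCl (2.4 equiv), Et3N (3 equiv), DMAP (5 mol %), CH2Cl2, 0 °C → rt
Reagents that add atoms: pivaloyl chloride, SMILES CC(C)(C)C(=O)Cl
Why: DMAP-catalysed O-acylation of both phenols with an acid chloride should outrun base-induced lactonisation of the 2-OH onto the ester, and the bulky, electron-withdrawing pivalates mask ring B, acidify the benzylic CH2 and can be removed at the end without acid.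

Step 3
Reactants: 3 methyl 2,4-bis(pivaloyloxy)phenylacetate; 4 N,N-dimethylformamide dimethyl acetal
Product: 5 methyl (E)-2-[2,4-bis(pivaloyloxy)phenyl]-3-(dimethylamino)acrylate
Conditions: 4 (3 equiv), toluene, 100 °C, slow N2 sweep to carry off MeOH
Reagents that add atoms: none
Why: Aminomethylenation of a C–H acid with an amide acetal: the methoxide of the formamidinium methoxide ion pair deprotonates the doubly activated CH2, the enolate adds to Me2N=CH–OMe+ and methanol is lost to give the push–pull E-enaminoester, while removal of methanol and the steric shielding of the pivaloyl carbonyls should hold back transesterification and O-to-C acyl transfer.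

Step 4
Reactants: 5 methyl (E)-2-[2,4-bis(pivaloyloxy)phenyl]-3-(dimethylamino)acrylate; 6 phloroglucinol (anhydrous)
Product: 8 3-[2,4-bis(pivaloyloxy)phenyl]-5,7-dihydroxycoumarin, via trihydroxyphenyl Z-acrylate 7 (not isolated)
Conditions: 6 (1.5 equiv), glacial AcOH, 100 °C → reflux, N2
Reagents that add atoms: none
Why: Acetic acid protonates the push–pull alkene of 5 at C3 (coumarin numbering) and so exposes a Me2N+=C4H iminium carbon, which a ring carbon of 6 attacks in a Mannich/Friedel–Crafts sense to make C4–C4a; after rearomatisation the benzylic amine leaves, pushed out by the ortho and para hydroxyls, and loss of the acidic C3–H gives acrylate 7. Since C4 passes through an sp3 state the alkene geometry is not inherited from 5, and the Z isomer, in which a hydroxyl next to C4a lies beside the ester, is drained by 6-exo-trig attack of that oxygen on the ester carbonyl (O1–C2) with loss of methanol, which closes the pyranone, the only ring formed. The closest known reactions are the acetic acid annulations of phenols, naphthols and cyclic 1,3-diones with 2-substituted 3-(dimethylamino)propenoates to 3-substituted coumarins and pyran-2-ones, and the Pechmann condensation of phloroglucinol with α-formyl arylacetates. No stereocentre is created, and no site selectivity is asked of 6 because its three C–H positions and the two hydroxyls beside each of them are equivalent, so every pathway ends in the same 5,7-diol 8. What the step does need is chemoselectivity: a single annulation, secured by the lactone, which makes ring A of 8 far less nucleophilic than 6 (used in slight excess), and silence of ring B, secured by its two electron-withdrawing acyloxy groups. The hindered pivalates should stand hot acetic acid, and the liberated dimethylamine is held as its acetate salt and cannot aminolyse them.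

Step 5
Reactants: 8 3-[2,4-bis(pivaloyloxy)phenyl]-5,7-dihydroxycoumarin
Product: 9 3-[2,4-bis(pivaloyloxy)phenyl]-5-hydroxy-7-methoxycoumarin
Conditions: MeI (1.05 equiv), KHCO3 (1.5 equiv), DMF, rt
Reagents that add atoms: iodomethane, SMILES CI
Why: Williamson-type O-methylation under weak-base control: the umbelliferone-type 7-OH, para to the C4a–C4=C3–C2=O chain and free of the peri contact with C4–H that crowds the 5-OH, is the more acidic and more accessible phenol, so hydrogencarbonate should ionise it preferentially and one equivalent of iodomethane should cap it, the minor O5-methyl and dimethyl ethers being removed by chromatography.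

Step 6
Reactants: 9 3-[2,4-bis(pivaloyloxy)phenyl]-5-hydroxy-7-methoxycoumarin
Product: 10 3-[2,4-bis(pivaloyloxy)phenyl]-7-methoxy-5-(2-methylbut-3-yn-2-yloxy)coumarin
Conditions: 3-chloro-3-methylbut-1-yne (1.5 equiv), DBU (1.6 equiv), CuCl2·2H2O (2 mol %), MeCN, 0 °C
Reagents that add atoms: 3-chloro-3-methylbut-1-yne, SMILES CC(C)(Cl)C#C
Why: Copper-catalysed propargylic etherification of a phenol with a tertiary propargylic chloride (Godfrey-type conditions): the copper acetylide ionises to an allenylidene-type electrophile that the only free phenoxide, O5, captures at the tertiary carbon, and the low temperature should spare the pivalates and prevent chromene formation.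

Step 7
Reactants: 10 3-[2,4-bis(pivaloyloxy)phenyl]-7-methoxy-5-(2-methylbut-3-yn-2-yloxy)coumarin
Product: 11 3-[2,4-bis(pivaloyloxy)phenyl]-7-methoxy-5-(2-methylbut-3-en-2-yloxy)coumarin
Conditions: H2 (1 atm), Lindlar catalyst, quinoline, EtOAc, rt, stopped after one equivalent of H2
Reagents that add atoms: none
Why: Lindlar semihydrogenation: the poisoned palladium surface should reduce the terminal alkyne to the vinyl group and stop there if hydrogen uptake is followed, leaving the conjugated C3=C4 bond and the aryl esters untouched.

Step 8
Reactants: 11 3-[2,4-bis(pivaloyloxy)phenyl]-7-methoxy-5-(2-methylbut-3-en-2-yloxy)coumarin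
Product: 13 3-[2,4-bis(pivaloyloxy)phenyl]-5-hydroxy-7-methoxy-6-(3-methylbut-2-enyl)coumarin, via C6-prenyl dienone 12 (not isolated)
Conditions: PhNEt2 (degassed), 130 °C, Ar
Reagents that add atoms: none
Why: Aromatic Claisen rearrangement: of the two positions ortho to O5, C4a is a ring-fusion carbon that cannot rearomatise, so the [3,3] shift delivers the allyl terminus to C6 with allylic inversion (1,1-dimethylallyl on oxygen becomes prenyl on carbon), and the amine solvent should speed enolisation of dienone 12 ahead of a Cope shift to C8 and suppress acid-catalysed loss of isoprene or chroman closure.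

Step 9
Reactants: 13 3-[2,4-bis(pivaloyloxy)phenyl]-5-hydroxy-7-methoxy-6-(3-methylbut-2-enyl)coumarin
Product: 14 3-(2,4-dihydroxyphenyl)-5-hydroxy-7-methoxy-6-(3-methylbut-2-enyl)coumarin (CNP0305155.0)
Conditions: NaOMe (5 equiv), MeOH–THF, 0 °C → rt; then 1 M HCl, 0 °C, to pH 4
Reagents that add atoms: none
Why: Zemplén-type transesterification: methoxide cleaves the aryl pivalates because phenoxides are good leaving groups, the base-only conditions cannot cyclise the 5-OH onto the prenyl alkene or touch the methyl ether, and any reversible methanolysis of the lactone is undone on acidification since the Z-configured 2-hydroxycinnamate relactonises.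

## Compound list

1 | 2,4-dihydroxyphenylacetic acid | OC(=O)Cc1ccc(O)cc1O | starting material
2 | methyl 2,4-dihydroxyphenylacetate | COC(=O)Cc1ccc(O)cc1O | intermediate
3 | methyl 2,4-bis(pivaloyloxy)phenylacetate | COC(=O)Cc1ccc(OC(=O)C(C)(C)C)cc1OC(=O)C(C)(C)C | intermediate
4 | N,N-dimethylformamide dimethyl acetal | COC(OC)N(C)C | starting material
5 | methyl (E)-2-[2,4-bis(pivaloyloxy)phenyl]-3-(dimethylamino)acrylate | COC(=O)/C(=C/N(C)C)c1ccc(OC(=O)C(C)(C)C)cc1OC(=O)C(C)(C)C | intermediate
6 | phloroglucinol | Oc1cc(O)cc(O)c1 | starting material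
7 | methyl (Z)-2-[2,4-bis(pivaloyloxy)phenyl]-3-(2,4,6-trihydroxyphenyl)acrylate (not isolated) | COC(=O)/C(=C\c1c(O)cc(O)cc1O)c1ccc(OC(=O)C(C)(C)C)cc1OC(=O)C(C)(C)C | intermediate
8 | 3-[2,4-bis(pivaloyloxy)phenyl]-5,7-dihydroxycoumarin | Oc1cc(O)c2cc(-c3ccc(OC(=O)C(C)(C)C)cc3OC(=O)C(C)(C)C)c(=O)oc2c1 | intermediate
9 | 3-[2,4-bis(pivaloyloxy)phenyl]-5-hydroxy-7-methoxycoumarin | COc1cc(O)c2cc(-c3ccc(OC(=O)C(C)(C)C)cc3OC(=O)C(C)(C)C)c(=O)oc2c1 | intermediate
10 | 3-[2,4-bis(pivaloyloxy)phenyl]-7-methoxy-5-(2-methylbut-3-yn-2-yloxy)coumarin | COc1cc(OC(C)(C)C#C)c2cc(-c3ccc(OC(=O)C(C)(C)C)cc3OC(=O)C(C)(C)C)c(=O)oc2c1 | intermediate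
11 | 3-[2,4-bis(pivaloyloxy)phenyl]-7-methoxy-5-(2-methylbut-3-en-2-yloxy)coumarin | COc1cc(OC(C)(C)C=C)c2cc(-c3ccc(OC(=O)C(C)(C)C)cc3OC(=O)C(C)(C)C)c(=O)oc2c1 | intermediate
12 | 3-[2,4-bis(pivaloyloxy)phenyl]-7-methoxy-6-(3-methylbut-2-enyl)-2H-chromene-2,5(6H)-dione (racemic at C6, transient, not isolated) | COC1=CC2=C(C=C(c3ccc(OC(=O)C(C)(C)C)cc3OC(=O)C(C)(C)C)C(=O)O2)C(=O)C1CC=C(C)C | intermediate
13 | 3-[2,4-bis(pivaloyloxy)phenyl]-5-hydroxy-7-methoxy-6-(3-methylbut-2-enyl)coumarin | COc1cc2oc(=O)c(-c3ccc(OC(=O)C(C)(C)C)cc3OC(=O)C(C)(C)C)cc2c(O)c1CC=C(C)C | intermediate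
14 | 3-(2,4-dihydroxyphenyl)-5-hydroxy-7-methoxy-6-(3-methylbut-2-enyl)coumarin | COc1cc2oc(=O)c(-c3ccc(O)cc3O)cc2c(O)c1CC=C(C)C | target

## Step count and risks

Total step count: 9.
Longest linear sequence: 9 steps (1 → 14). Compounds 4 and 6 enter as bought reagents.

**Step 5 (mono-methylation).**
- What may go wrong: discrimination between O7 and O5 may be insufficient and over-methylation may occur, because the coumarin lacks the peri carbonyl hydrogen bond that shields a flavonoid 5-OH.
- The site of methylation should be checked by NOE. An O7-methyl should contact H6 and H8, whereas an O5-methyl should contact H4 and H6.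
- Fallback: it sets out from 8 and comes back at 9, and replaces kinetic alkylation by a protect-and-release sequence. Acetylation (Ac2O, pyridine, rt) should give 5,7-diacetoxy-3-[2,4-bis(pivaloyloxy)phenyl]coumarin F1. Thiolysis (PhSH, imidazole, NMP, 0 °C) should remove the ester of the better leaving phenoxide, O7, to give 5-acetoxy-3-[2,4-bis(pivaloyloxy)phenyl]-7-hydroxycoumarin F2. The single free phenol is then methylated under neutral Mitsunobu conditions (MeOH, PPh3, DIAD, THF) to 5-acetoxy-3-[2,4-bis(pivaloyloxy)phenyl]-7-methoxycoumarin F3. A short cold methanolysis (K2CO3, MeOH, 0 °C) should take off the unhindered acetate while the pivalates stay, giving 9.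

**Step 4 (annulation).**
- What may go wrong: C-attack on the hindered α-aryl iminium ion may be slow, a second phloroglucinol molecule may capture the quinone-methide stage, and the pivalates may undergo acidolysis on long heating.
- Fallback: it sets out from 6 and 3 and comes back at 8. It reverses the polarity, so that C4 is placed on the phloroglucinol ring first and C3–C4 is made by an aldol condensation. Vilsmeier–Haack formylation of 6 (POCl3, DMF, EtOAc, then water) gives the still symmetric 2,4,6-trihydroxybenzaldehyde F4. SN2 demethylation of ester 3 (LiI, EtOAc, reflux, then cold dilute acid) should give 2,4-bis(pivaloyloxy)phenylacetic acid F5. Perkin–Oglialoro condensation of the two (Ac2O, Et3N, 100 °C) should close the pyranone and acetylate the remaining phenols, giving 5,7-diacetoxy-3-[2,4-bis(pivaloyloxy)phenyl]coumarin F1, the compound also met in the fallback to step 5. Cold methanolysis of both acetates (K2CO3, MeOH, 0 °C) returns 8.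

**Step 3 (aminomethylenation).**
- What may go wrong: conversion of the only moderately acidic CH2 may be incomplete, the pivalates may be lost to methoxide, and the ortho pivaloyl group may migrate to the enolate carbon.
- Fallback: it sets out from 3 and comes back at 5, and avoids free alkoxide altogether. Titanium-mediated crossed Claisen formylation (TiCl4, Et3N, HCO2Me, CH2Cl2, 0 °C) should give methyl (Z)-2-[2,4-bis(pivaloyloxy)phenyl]-3-hydroxyacrylate F6, the enol form of the α-formyl ester. Condensation with dimethylamine (2 M in THF, 1.1 equiv, MgSO4, rt) should then give 5.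

## Further compounds

F1 | step 5 | 5,7-diacetoxy-3-[2,4-bis(pivaloyloxy)phenyl]coumarin | CC(=O)Oc1cc(OC(C)=O)c2cc(-c3ccc(OC(=O)C(C)(C)C)cc3OC(=O)C(C)(C)C)c(=O)oc2c1
F2 | step 5 | 5-acetoxy-3-[2,4-bis(pivaloyloxy)phenyl]-7-hydroxycoumarin | Oc1cc(OC(C)=O)c2cc(-c3ccc(OC(=O)C(C)(C)C)cc3OC(=O)C(C)(C)C)c(=O)oc2c1
F3 | step 5 | 5-acetoxy-3-[2,4-bis(pivaloyloxy)phenyl]-7-methoxycoumarin | COc1cc(OC(C)=O)c2cc(-c3ccc(OC(=O)C(C)(C)C)cc3OC(=O)C(C)(C)C)c(=O)oc2c1
F4 | step 4 | 2,4,6-trihydroxybenzaldehyde | O=Cc1c(O)cc(O)cc1O
F5 | step 4 | 2,4-bis(pivaloyloxy)phenylacetic acid | OC(=O)Cc1ccc(OC(=O)C(C)(C)C)cc1OC(=O)C(C)(C)C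
F6 | step 3 | methyl (Z)-2-[2,4-bis(pivaloyloxy)phenyl]-3-hydroxyacrylate | COC(=O)/C(=C\O)c1ccc(OC(=O)C(C)(C)C)cc1OC(=O)C(C)(C)C
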